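(The numbers in the tables were computed with made-up constants.)

The blue run had 29.3 % of its monomer in chains at 0.833 h, then fell to a plateau near 21.2 % (mean of the last 3 readings), and that fall is what the dispute turns on.

in all of them: free monomer 0.026 M; initiator 1.5 mM
- green: protic impurity 6.4 mM; run made earlier
- blue: protic impurity 11 mM; run made earlier
- Thursday's: protic impurity 5.20 mM; time 12 h
- Saturday's: protic impurity 8.00 mM; time 12 h

| green: time / h | green: monomer in chains / % | blue: time / h | blue: monomer in chains / % |
|---|---|---|---|
| 1.00 | 40.7 | 0.833 | 29.3 |
| 1.50 | 41.1 | 2.50 | 22.6 |
| 2.50 | 38.8 | 4.00 | 21.0 |
| 4.00 | 39.3 | 6.00 | 21.8 |
| 8.00 | 39.1 | 10.0 | 21.0 |
| 12.0 | 39.6 | 12.0 | 20.8 |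

(standard deviation of a reading: 0.5 percentage points)

- the average divides the monomer in chains by the number of chains begun, living and dead together
- the numbers in the tables scatter by 0.5 percentage points (one standard deviation)
- the earlier runs do not show the number of chains; that part of a forecast is a guess

1. which of the two ends with the longer chains by the average number of monomer units in a chain (chains begun, living or dead) ("neither" if they lie within 10 %) (Thursday's / Saturday's / neither)
2. average number of monomer units in a chain (chains begun, living or dead) at the end, Thursday's
3. average number of monomer units in a chain (chains begun, living or dead) at the end, Saturday's

The forecast reads the runs as a race: “More impurity clearly stops growth earlier, which looks like a race between propagation and protic killing.” Its curve through the plateaus gives 46 % for Thursday's and 31 % for Saturday's. With one chain per initiator, that means averages of 8 and 5.4, so Thursday's ends longer.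

I read a balance instead. A chain that has merely stopped keeps its monomer, so I take blue's fall to mean that chains give monomer back until a steady level of free monomer stands against them. Suppose also that each protic impurity takes one free monomer for good. Then define the remainder r as charged monomer minus impurity minus monomer in chains on the plateau; I read it as the equilibrium monomer concentration, which on this view should not move with impurity.

The green plateau, 39.3 % by the same mean, gives 9.37 mM, and blue gives 9.49 mM. Their gap of 0.120 mM is far smaller than the 4.60 mM between their impurities, so I take their mean, 9.43 mM, as the remainder r, the monomer neither in chains nor quenched on the plateau.

My average is (charged monomer − impurity − r) divided by initiator, the same guess at chain number as the forecast makes. That gives 7.58 for Thursday's and 5.71 for Saturday's, which is closer together than the forecast's pair.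

The flasks give 7.58 for Thursday's and 5.71 for Saturday's, so Thursday's ends longer, and the forecast stands within its tolerance.

    monomer in chains + living end → free monomer + living end, rate k1*[living end] as long as [monomer in chains] is above zero (k = 0.00830 /s)
    free monomer + initiator → living end + monomer in chains (k = 0.0970 /M/s)
    free monomer + living end → monomer in chains + living end, rate k3*[living end]*[free monomer] (k = 0.880 /M/s)
    protic impurity + free monomer → quenched substrate (k = 0.0560 /M/s)

The race view keeps the opening of Thursday's: the impurity's half-life of 0.13 h, by its reaction with free monomer alone at the charged amounts, is shorter than the 1.3 h half-life of free monomer by its step with initiator alone, and 0 % of the impurity is left at the end. The neighbouring flask is Thursday's with 0.065 M of free monomer charged. The same r predicts an average of 33.6 there. That flask gives 33.6, with 77.5 % of its monomer in chains and 15 % still free.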